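Ring C of the dihydroflavonol half is disconnected at O1–C2 and C3–C4. Ring A already holds O1 on C8a and C4 on C4a, which is a salicylaldehyde, while C2, C3 and ring B (the 4-hydroxyphenyl group) are the β-carbon, α-carbon and aryl group of a cinnamaldehyde. An amine-catalysed domino oxa-Michael–aldol condensation exploits exactly this pattern: in one operation it forms both bonds, closes ring C as a 2-aryl-2H-chromene-3-carbaldehyde and sets C2. Its precursor is a perbenzylated biaryl in which the apigenin unit is already joined to the salicylaldehyde ring. The formyl group is then excised, C2 directs the oxygenation of C3, C4 is oxidised and the benzyl ethers are removed.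

Key step: step 12

Remark: the biaryl axis (C8 of the chromanone unit to C3' of the flavone) carries three ortho oxygen substituents and has no axial descriptor in the target; it is assumed to rotate at room temperature, so intermediates may show rotamers but no atropisomer has to be controlled.

Abbreviation used in names: Ar* = 2-(benzyloxy)-5-[5,7-bis(benzyloxy)-4-oxo-4H-chromen-2-yl]phenyl, that is the tri-O-benzylapigenin unit bonded through C3' of its ring B.

Step 1
Reactants: 1 2',4',6'-trihydroxyacetophenone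
Product: 2 1-[2,4-bis(benzyloxy)-6-hydroxyphenyl]ethan-1-one
Conditions: BnBr (2.05 equiv), K2CO3 (2.2 equiv), DMF, rt
Reagents that add atoms: benzyl bromide BrCc1ccccc1
Why: Williamson etherification in which the hydroxyl hydrogen-bonded to the acetyl group is the least nucleophilic, so two equivalents of benzyl bromide should alkylate only the other two hydroxyls.

Step 2
Reactants: 3 4-hydroxy-3-iodobenzaldehyde
Product: 4 4-(benzyloxy)-3-iodobenzaldehyde
Conditions: BnBr (1.1 equiv), K2CO3, DMF, rt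
Reagents that add atoms: benzyl bromide BrCc1ccccc1
Why: Williamson etherification of a phenol under carbonate conditions that leave the aldehyde and the aryl iodide untouched.

Step 3
Reactants: 2 1-[2,4-bis(benzyloxy)-6-hydroxyphenyl]ethan-1-one, 4 4-(benzyloxy)-3-iodobenzaldehyde
Product: 5 (E)-1-[2,4-bis(benzyloxy)-6-hydroxyphenyl]-3-[4-(benzyloxy)-3-iodophenyl]prop-2-en-1-one
Conditions: KOH (50% aq), EtOH/THF, rt
Reagents that add atoms: none
Why: Claisen–Schmidt condensation of a methyl ketone with a non-enolisable aldehyde, which should give the thermodynamically preferred (E)-chalcone.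

Step 4
Reactants: 5 (E)-1-[2,4-bis(benzyloxy)-6-hydroxyphenyl]-3-[4-(benzyloxy)-3-iodophenyl]prop-2-en-1-one
Product: 6 5,7-bis(benzyloxy)-2-[4-(benzyloxy)-3-iodophenyl]-4H-chromen-4-one
Conditions: I2 (10 mol%), DMSO, 120 °C
Reagents that add atoms: none
Why: Iodine-catalysed oxidative cyclisation of a 2'-hydroxychalcone with DMSO as terminal oxidant, the standard flavone synthesis, which should tolerate the aryl iodide and the benzyl ethers.

Step 5
Reactants: 7 phloroglucinol
Product: 8 3,5-bis(methoxymethoxy)phenol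
Conditions: MOMCl (2.0 equiv), iPr2NEt (2.2 equiv), THF/CH2Cl2, 0 °C to rt
Reagents that add atoms: chloromethyl methyl ether COCCl
Why: O-alkylation of a phenol with an α-chloro ether (acetal formation), in which two equivalents should make the bis-ether the main component of a separable mixture whose mono- and tris-ethers can be recycled.

Step 6
Reactants: 8 3,5-bis(methoxymethoxy)phenol
Product: 9 1-(benzyloxy)-3,5-bis(methoxymethoxy)benzene
Conditions: BnBr (1.2 equiv), K2CO3, DMF, rt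
Reagents that add atoms: benzyl bromide BrCc1ccccc1
Why: Williamson etherification of the one remaining phenol, placing the benzyl group on the oxygen that ends para to the biaryl bond.

Step 7
Reactants: 9 1-(benzyloxy)-3,5-bis(methoxymethoxy)benzene, 6 5,7-bis(benzyloxy)-2-[4-(benzyloxy)-3-iodophenyl]-4H-chromen-4-one
Product: 12 5,7-bis(benzyloxy)-2-{4-(benzyloxy)-3-[4-(benzyloxy)-2,6-bis(methoxymethoxy)phenyl]phenyl}-4H-chromen-4-one, via aryllithium 10 (not isolated), via arylzinc chloride 11 (not isolated)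
Conditions: n-BuLi (1.05 equiv to 9), THF, 0 °C; ZnCl2 (1.1 equiv), 0 °C to rt; then 6 (0.7 equiv), Pd2(dba)3 (2 mol%), SPhos (8 mol%), THF, 65 °C
Reagents that add atoms: none
Why: Directed ortho-metalation at the carbon flanked by two chelating MOM ethers, transmetalation to zinc and Negishi cross-coupling at zerovalent palladium with a bulky biarylphosphine, which should tolerate the flavone carbonyl and the tri-ortho-substituted biaryl being formed.

Step 8
Reactants: 12 5,7-bis(benzyloxy)-2-{4-(benzyloxy)-3-[4-(benzyloxy)-2,6-bis(methoxymethoxy)phenyl]phenyl}-4H-chromen-4-one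
Product: 13 5,7-bis(benzyloxy)-2-{4-(benzyloxy)-3-[4-(benzyloxy)-2,6-dihydroxyphenyl]phenyl}-4H-chromen-4-one
Conditions: conc. HCl (cat.), MeOH/THF, 50 °C
Reagents that add atoms: none
Why: Acid-catalysed acetal exchange with methanol should remove both MOM groups without touching benzyl ethers or the flavone, leaving a resorcinol ring with two equivalent free positions.

Step 9
Reactants: 13 5,7-bis(benzyloxy)-2-{4-(benzyloxy)-3-[4-(benzyloxy)-2,6-dihydroxyphenyl]phenyl}-4H-chromen-4-one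
Product: 15 6-(benzyloxy)-2,4-dihydroxy-3-Ar*-benzaldehyde, via iminium chloride 14 (not isolated)
Conditions: POCl3 (1.5 equiv), DMF (3 equiv), MeCN, 0 °C to rt; then H2O, 50 °C
Reagents that add atoms: N,N-dimethylformamide CN(C)C=O; water O
Why: Vilsmeier–Haack formylation at the position activated by three oxygen substituents, where the two open positions are equivalent so only one mono-aldehyde can form, the first formyl group deactivates the ring and the flavone ring A is deactivated by its carbonyl.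

Step 10
Reactants: 15 6-(benzyloxy)-2,4-dihydroxy-3-Ar*-benzaldehyde
Product: 16 4,6-bis(benzyloxy)-2-hydroxy-3-Ar*-benzaldehyde
Conditions: BnBr (1.05 equiv), K2CO3 (1.1 equiv), DMF, rt
Reagents that add atoms: benzyl bromide BrCc1ccccc1
Why: Williamson etherification that should select the more acidic, non-chelated hydroxyl para to the aldehyde, while the ortho hydroxyl stays locked in its hydrogen bond to the carbonyl.

Step 11
Reactants: 17 4-(benzyloxy)benzaldehyde
Product: 18 (E)-3-[4-(benzyloxy)phenyl]prop-2-enal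
Conditions: Ph3P=CHCHO (1.2 equiv), toluene, 80 °C
Reagents that add atoms: (triphenylphosphoranylidene)acetaldehyde O=CC=P(c1ccccc1)(c1ccccc1)c1ccccc1
Why: Wittig olefination with a stabilised ylide, which should give the two-carbon homologated (E)-enal.

Step 12
Reactants: 16 4,6-bis(benzyloxy)-2-hydroxy-3-Ar*-benzaldehyde, 18 (E)-3-[4-(benzyloxy)phenyl]prop-2-enal
Product: 22 (2R)-5,7-bis(benzyloxy)-2-[4-(benzyloxy)phenyl]-8-Ar*-2H-chromene-3-carbaldehyde, via iminium ion 19 (not isolated), via oxa-Michael enamine 20 (not isolated), via aldol iminium ion 21 (not isolated)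
Conditions: (S)-2-[diphenyl(trimethylsilyloxy)methyl]pyrrolidine (20 mol%), 2-nitrobenzoic acid (20 mol%), 4 Å MS, toluene, rt to 40 °C
Reagents that add atoms: none
Why: The (S)-catalyst condenses with enal 18 to the (E)-iminium ion 19, whose β-carbon is attacked by the phenolic oxygen of 16 (O1–C2 bond) to give enamine 20; the enamine carbon then adds to the adjacent aryl aldehyde (C3–C4 bond) to give 21, and loss of water with hydrolysis of the iminium ion should release 22 and the amine. The closest known reaction type is the secondary-amine-catalysed enantioselective domino oxa-Michael–aldol condensation of salicylaldehydes with enals that gives 2-substituted 2H-chromene-3-carbaldehydes, here stretched to a hindered 3-aryl salicylaldehyde and an electron-rich enal. Ring C is closed in a 6-(enolexo)-exo-trig aldol addition, and the following dehydration, which conjugates C3=C4 with ring A and the formyl group, makes the closure irreversible. The only new stereocentre, C2, is set by the catalyst: its diphenyl(trimethylsilyloxy)methyl group covers the Re face of the β-carbon, so oxygen should add to the Si face, which corresponds to (2R). The step needs conjugate addition by the phenol instead of 1,2-addition and aldol closure onto the salicylaldehyde carbonyl instead of enal self-condensation; both are secured because the single free hydroxyl of 16 sits ortho to the only aryl aldehyde, so the tethered enamine can reach only that carbonyl, and every other oxygen is benzylated.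

Step 13
Reactants: 22 (2R)-5,7-bis(benzyloxy)-2-[4-(benzyloxy)phenyl]-8-Ar*-2H-chromene-3-carbaldehyde
Product: 23 (2S)-5,7-bis(benzyloxy)-2-[4-(benzyloxy)phenyl]-8-Ar*-2H-chromene
Conditions: RhCl(PPh3)3 (1.1 equiv), toluene (degassed), 80 °C
Reagents that add atoms: none
Why: Tsuji–Wilkinson decarbonylation (oxidative addition of the formyl C–H bond to monovalent rhodium, CO extrusion, C–H reductive elimination) should replace CHO by H without moving C3=C4 or touching C2, whose descriptor changes from R to S only because C3 now ranks below the aryl group.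

Step 14
Reactants: 23 (2S)-5,7-bis(benzyloxy)-2-[4-(benzyloxy)phenyl]-8-Ar*-2H-chromene
Product: 24 (2R,3S,4S)-5,7-bis(benzyloxy)-2-[4-(benzyloxy)phenyl]-8-Ar*-3,4-dihydro-2H-chromene-3,4-diol
Conditions: OsO4 (5 mol%), NMO (1.5 equiv), acetone/THF/H2O, rt
Reagents that add atoms: osmium tetroxide O=[Os](=O)(=O)=O; N-methylmorpholine N-oxide C[N+]1([O-])CCOCC1; water O
Why: OsO4-catalysed syn-dihydroxylation of the electron-rich C3=C4 bond should occur on the face opposite the C2 aryl group, so C2 sets C3 (hydroxyl trans to ring B) and C4 (cis to the 3-hydroxyl) by substrate control, while the electron-poor flavone double bond is spared.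

Step 15
Reactants: 24 (2R,3S,4S)-5,7-bis(benzyloxy)-2-[4-(benzyloxy)phenyl]-8-Ar*-3,4-dihydro-2H-chromene-3,4-diol
Product: 25 (2R,3R)-5,7-bis(benzyloxy)-2-[4-(benzyloxy)phenyl]-3-hydroxy-8-Ar*-2,3-dihydro-4H-chromen-4-one
Conditions: DDQ (1.2 equiv), CH2Cl2, 0 °C to rt
Reagents that add atoms: none
Why: DDQ oxidation of an electron-rich benzylic alcohol by hydride abstraction from C4–H, which is activated by the ortho and para oxygen donors of ring A, should leave the non-benzylic C3 carbinol untouched and avoids the glycol cleavage that metal oxide oxidants can cause; C3 keeps its configuration (3R by the changed ranking).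

Step 16
Reactants: 25 (2R,3R)-5,7-bis(benzyloxy)-2-[4-(benzyloxy)phenyl]-3-hydroxy-8-Ar*-2,3-dihydro-4H-chromen-4-one
Product: 26 (2R,3R)-3,5,7-trihydroxy-8-[2-hydroxy-5-(5,7-dihydroxy-4-oxo-4H-chromen-2-yl)phenyl]-2-(4-hydroxyphenyl)-2,3-dihydro-4H-chromen-4-one
Conditions: H2 (1 atm), 10% Pd/C, THF/MeOH, rt
Reagents that add atoms: none
Why: Catalytic hydrogenolysis of the six aryl benzyl ethers under neutral conditions should leave the chromanone, the flavone and the trans C2/C3 stereocentres intact.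

Compound list
1 | 2',4',6'-trihydroxyacetophenone | CC(=O)c1c(O)cc(O)cc1O | starting material
2 | 1-[2,4-bis(benzyloxy)-6-hydroxyphenyl]ethan-1-one | CC(=O)c1c(O)cc(OCc2ccccc2)cc1OCc1ccccc1 | intermediate
3 | 4-hydroxy-3-iodobenzaldehyde | O=Cc1ccc(O)c(I)c1 | starting material
4 | 4-(benzyloxy)-3-iodobenzaldehyde | O=Cc1ccc(OCc2ccccc2)c(I)c1 | intermediate
5 | (E)-1-[2,4-bis(benzyloxy)-6-hydroxyphenyl]-3-[4-(benzyloxy)-3-iodophenyl]prop-2-en-1-one | O=C(/C=C/c1ccc(OCc2ccccc2)c(I)c1)c1c(O)cc(OCc2ccccc2)cc1OCc1ccccc1 | intermediate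
6 | 5,7-bis(benzyloxy)-2-[4-(benzyloxy)-3-iodophenyl]-4H-chromen-4-one | O=c1cc(-c2ccc(OCc3ccccc3)c(I)c2)oc2cc(OCc3ccccc3)cc(OCc3ccccc3)c12 | intermediate
7 | phloroglucinol | Oc1cc(O)cc(O)c1 | starting material
8 | 3,5-bis(methoxymethoxy)phenol | COCOc1cc(O)cc(OCOC)c1 | intermediate
9 | 1-(benzyloxy)-3,5-bis(methoxymethoxy)benzene | COCOc1cc(OCc2ccccc2)cc(OCOC)c1 | intermediate
10 | [4-(benzyloxy)-2,6-bis(methoxymethoxy)phenyl]lithium | [Li]c1c(OCOC)cc(OCc2ccccc2)cc1OCOC | intermediate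
11 | [4-(benzyloxy)-2,6-bis(methoxymethoxy)phenyl]zinc chloride | Cl[Zn]c1c(OCOC)cc(OCc2ccccc2)cc1OCOC | intermediate
12 | 5,7-bis(benzyloxy)-2-{4-(benzyloxy)-3-[4-(benzyloxy)-2,6-bis(methoxymethoxy)phenyl]phenyl}-4H-chromen-4-one | COCOc1cc(OCc2ccccc2)cc(OCOC)c1-c1cc(-c2cc(=O)c3c(OCc4ccccc4)cc(OCc4ccccc4)cc3o2)ccc1OCc1ccccc1 | intermediate
13 | 5,7-bis(benzyloxy)-2-{4-(benzyloxy)-3-[4-(benzyloxy)-2,6-dihydroxyphenyl]phenyl}-4H-chromen-4-one | Oc1cc(OCc2ccccc2)cc(O)c1-c1cc(-c2cc(=O)c3c(OCc4ccccc4)cc(OCc4ccccc4)cc3o2)ccc1OCc1ccccc1 | intermediate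
14 | N-[(6-(benzyloxy)-3-{2-(benzyloxy)-5-[5,7-bis(benzyloxy)-4-oxo-4H-chromen-2-yl]phenyl}-2,4-dihydroxyphenyl)methylidene]-N-methylmethanaminium chloride | C[N+](C)=Cc1c(OCc2ccccc2)cc(O)c(-c2cc(-c3cc(=O)c4c(OCc5ccccc5)cc(OCc5ccccc5)cc4o3)ccc2OCc2ccccc2)c1O.[Cl-] | intermediate
15 | 6-(benzyloxy)-3-{2-(benzyloxy)-5-[5,7-bis(benzyloxy)-4-oxo-4H-chromen-2-yl]phenyl}-2,4-dihydroxybenzaldehyde | O=Cc1c(OCc2ccccc2)cc(O)c(-c2cc(-c3cc(=O)c4c(OCc5ccccc5)cc(OCc5ccccc5)cc4o3)ccc2OCc2ccccc2)c1O | intermediate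
16 | 4,6-bis(benzyloxy)-3-{2-(benzyloxy)-5-[5,7-bis(benzyloxy)-4-oxo-4H-chromen-2-yl]phenyl}-2-hydroxybenzaldehyde | O=Cc1c(OCc2ccccc2)cc(OCc2ccccc2)c(-c2cc(-c3cc(=O)c4c(OCc5ccccc5)cc(OCc5ccccc5)cc4o3)ccc2OCc2ccccc2)c1O | intermediate
17 | 4-(benzyloxy)benzaldehyde | O=Cc1ccc(OCc2ccccc2)cc1 | starting material
18 | (E)-3-[4-(benzyloxy)phenyl]prop-2-enal | O=C/C=C/c1ccc(OCc2ccccc2)cc1 | intermediate
19 | (2S)-1-{(E)-3-[4-(benzyloxy)phenyl]prop-2-enylidene}-2-[diphenyl(trimethylsilyloxy)methyl]pyrrolidinium 2-nitrobenzoate | C[Si](C)(C)OC(c1ccccc1)(c1ccccc1)[C@@H]1CCC[N+]1=C/C=C/c1ccc(OCc2ccccc2)cc1.[O-]C(=O)c1ccccc1[N+](=O)[O-] | intermediate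
20 | enamine of the catalyst with 3-(2-formyl-3,5-bis(benzyloxy)-6-Ar*-phenoxy)-3-[4-(benzyloxy)phenyl]propanal (new O1–C2 bond) | C[Si](C)(C)OC(c1ccccc1)(c1ccccc1)[C@@H]1CCCN1/C=C/[C@H](Oc1c(C=O)c(OCc2ccccc2)cc(OCc2ccccc2)c1-c1cc(-c2cc(=O)c3c(OCc4ccccc4)cc(OCc4ccccc4)cc3o2)ccc1OCc1ccccc1)c1ccc(OCc2ccccc2)cc1 | intermediate
21 | catalyst iminium ion of 5,7-bis(benzyloxy)-2-[4-(benzyloxy)phenyl]-4-hydroxy-8-Ar*-chromane-3-carbaldehyde (2-nitrobenzoate; C3 and C4 undefined) | C[Si](C)(C)OC(c1ccccc1)(c1ccccc1)[C@@H]1CCC[N+]1=CC1C(O)c2c(OCc3ccccc3)cc(OCc3ccccc3)c(-c3cc(-c4cc(=O)c5c(OCc6ccccc6)cc(OCc6ccccc6)cc5o4)ccc3OCc3ccccc3)c2O[C@@H]1c1ccc(OCc2ccccc2)cc1.[O-]C(=O)c1ccccc1[N+](=O)[O-] | intermediate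
22 | (2R)-5,7-bis(benzyloxy)-2-[4-(benzyloxy)phenyl]-8-{2-(benzyloxy)-5-[5,7-bis(benzyloxy)-4-oxo-4H-chromen-2-yl]phenyl}-2H-chromene-3-carbaldehyde | O=CC1=Cc2c(OCc3ccccc3)cc(OCc3ccccc3)c(-c3cc(-c4cc(=O)c5c(OCc6ccccc6)cc(OCc6ccccc6)cc5o4)ccc3OCc3ccccc3)c2O[C@@H]1c1ccc(OCc2ccccc2)cc1 | intermediate
23 | (2S)-5,7-bis(benzyloxy)-2-[4-(benzyloxy)phenyl]-8-{2-(benzyloxy)-5-[5,7-bis(benzyloxy)-4-oxo-4H-chromen-2-yl]phenyl}-2H-chromene | C1=Cc2c(OCc3ccccc3)cc(OCc3ccccc3)c(-c3cc(-c4cc(=O)c5c(OCc6ccccc6)cc(OCc6ccccc6)cc5o4)ccc3OCc3ccccc3)c2O[C@@H]1c1ccc(OCc2ccccc2)cc1 | intermediate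
24 | (2R,3S,4S)-5,7-bis(benzyloxy)-2-[4-(benzyloxy)phenyl]-8-{2-(benzyloxy)-5-[5,7-bis(benzyloxy)-4-oxo-4H-chromen-2-yl]phenyl}-3,4-dihydro-2H-chromene-3,4-diol | O[C@H]1c2c(OCc3ccccc3)cc(OCc3ccccc3)c(-c3cc(-c4cc(=O)c5c(OCc6ccccc6)cc(OCc6ccccc6)cc5o4)ccc3OCc3ccccc3)c2O[C@H](c2ccc(OCc3ccccc3)cc2)[C@H]1O | intermediate
25 | (2R,3R)-5,7-bis(benzyloxy)-2-[4-(benzyloxy)phenyl]-8-{2-(benzyloxy)-5-[5,7-bis(benzyloxy)-4-oxo-4H-chromen-2-yl]phenyl}-3-hydroxy-2,3-dihydro-4H-chromen-4-one | O=C1c2c(OCc3ccccc3)cc(OCc3ccccc3)c(-c3cc(-c4cc(=O)c5c(OCc6ccccc6)cc(OCc6ccccc6)cc5o4)ccc3OCc3ccccc3)c2O[C@H](c2ccc(OCc3ccccc3)cc2)[C@H]1O | intermediate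
26 | (2R,3R)-3,5,7-trihydroxy-8-[2-hydroxy-5-(5,7-dihydroxy-4-oxo-4H-chromen-2-yl)phenyl]-2-(4-hydroxyphenyl)-2,3-dihydro-4H-chromen-4-one | O=C1c2c(O)cc(O)c(-c3cc(-c4cc(=O)c5c(O)cc(O)cc5o4)ccc3O)c2O[C@H](c2ccc(O)cc2)[C@H]1O | target

Total step count: 16. Longest linear sequence: 12 steps (steps 1, 3, 4, 7, 8, 9, 10, 12, 13, 14, 15, 16).

Steps most likely to fail

Step 12. The oxa-Michael addition may not start because the phenol is hydrogen-bonded to the aldehyde and screened by the ortho aryl group, or slow catalysed addition may let an unselective background pathway erode the facial control at C2. Fallback (sets out from 16 and 18, comes back at 23, so step 13 is bypassed as well): aldehyde 16 is methylenated by Wittig olefination (Ph3P=CH2, THF) to 3,5-bis(benzyloxy)-2-ethenyl-6-Ar*-phenol F1. Enal 18 is reduced under Luche conditions (NaBH4, CeCl3·7H2O, MeOH) to (E)-3-[4-(benzyloxy)phenyl]prop-2-en-1-ol F2 and acylated (ClCO2Me, pyridine) to (E)-3-[4-(benzyloxy)phenyl]prop-2-en-1-yl methyl carbonate F3. Enantioselective allylic etherification of the lithium phenoxide of F1 with F3 ([Ir(cod)Cl]2, a binaphthol-derived phosphoramidite with a bis(1-phenylethyl)amino group, THF) should form the O1–C2 bond as the branched ether 2-{(1S)-1-[4-(benzyloxy)phenyl]prop-2-en-1-yloxy}-4,6-bis(benzyloxy)-1-ethenyl-3-Ar*-benzene F4, the ligand enantiomer being chosen for the (S) ether. Ring-closing metathesis (second-generation Grubbs catalyst, RuCl2(H2IMes)(PCy3)(=CHPh), CH2Cl2, 40 °C) then closes C3=C4 and gives 23.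

Step 13. Decarbonylation may stall at the acyl-rhodium stage of this hindered, conjugated aldehyde. At the temperature it needs, the C2 configuration may also erode through reversible electrocyclic opening of the 2H-chromene or through rhodium hydride-mediated alkene migration. Fallback (sets out from 16, comes back at 23): a formyl-free annulation followed by resolution. Commercial 1-(benzyloxy)-4-ethynylbenzene is hydroborated with catecholborane to 2-{(E)-2-[4-(benzyloxy)phenyl]ethenyl}-1,3,2-benzodioxaborole F5 and hydrolysed to (E)-2-[4-(benzyloxy)phenyl]ethenylboronic acid F6. Heating 16 with F6 and dibenzylamine (dioxane, 90 °C) should bring about Petasis borono-Mannich addition, loss of the amine and 6π-electrocyclisation to racemic 5,7-bis(benzyloxy)-2-[4-(benzyloxy)phenyl]-8-Ar*-2H-chromene F7. Preparative chromatography on a chiral stationary phase then delivers 23.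

Step 15. Hydride abstraction may not stop cleanly at the benzylic ketone: over-oxidation to the flavonol, competing abstraction of the C2 hydrogen next to the 4-benzyloxyphenyl ring, or acid-promoted ionisation of the C4 hydroxyl are possible. Fallback (sets out from 24, comes back at 25): the oxidation is made unambiguous by protection. The more accessible, non-benzylic 3-hydroxyl is silylated (TBSCl, imidazole, DMF) to (2R,3S,4S)-3-(tert-butyldimethylsilyloxy)-5,7-bis(benzyloxy)-2-[4-(benzyloxy)phenyl]-8-Ar*-chroman-4-ol F8. The remaining C4 hydroxyl is oxidised (DMP, NaHCO3, CH2Cl2) to (2R,3R)-3-(tert-butyldimethylsilyloxy)-5,7-bis(benzyloxy)-2-[4-(benzyloxy)phenyl]-8-Ar*-chroman-4-one F9. Desilylation (HF·pyridine, THF) gives 25.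

Further compounds
F1 | step 12 | 3,5-bis(benzyloxy)-2-ethenyl-6-{2-(benzyloxy)-5-[5,7-bis(benzyloxy)-4-oxo-4H-chromen-2-yl]phenyl}phenol | C=Cc1c(OCc2ccccc2)cc(OCc2ccccc2)c(-c2cc(-c3cc(=O)c4c(OCc5ccccc5)cc(OCc5ccccc5)cc4o3)ccc2OCc2ccccc2)c1O
F2 | step 12 | (E)-3-[4-(benzyloxy)phenyl]prop-2-en-1-ol | OC/C=C/c1ccc(OCc2ccccc2)cc1
F3 | step 12 | (E)-3-[4-(benzyloxy)phenyl]prop-2-en-1-yl methyl carbonate | COC(=O)OC/C=C/c1ccc(OCc2ccccc2)cc1
F4 | step 12 | 2-{(1S)-1-[4-(benzyloxy)phenyl]prop-2-en-1-yloxy}-4,6-bis(benzyloxy)-1-ethenyl-3-{2-(benzyloxy)-5-[5,7-bis(benzyloxy)-4-oxo-4H-chromen-2-yl]phenyl}benzene | C=C[C@H](Oc1c(C=C)c(OCc2ccccc2)cc(OCc2ccccc2)c1-c1cc(-c2cc(=O)c3c(OCc4ccccc4)cc(OCc4ccccc4)cc3o2)ccc1OCc1ccccc1)c1ccc(OCc2ccccc2)cc1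
F5 | step 13 | 2-{(E)-2-[4-(benzyloxy)phenyl]ethenyl}-1,3,2-benzodioxaborole | c1ccc2OB(/C=C/c3ccc(OCc4ccccc4)cc3)Oc2c1
F6 | step 13 | (E)-2-[4-(benzyloxy)phenyl]ethenylboronic acid | OB(O)/C=C/c1ccc(OCc2ccccc2)cc1
F7 | step 13 | racemic 5,7-bis(benzyloxy)-2-[4-(benzyloxy)phenyl]-8-{2-(benzyloxy)-5-[5,7-bis(benzyloxy)-4-oxo-4H-chromen-2-yl]phenyl}-2H-chromene | C1=Cc2c(OCc3ccccc3)cc(OCc3ccccc3)c(-c3cc(-c4cc(=O)c5c(OCc6ccccc6)cc(OCc6ccccc6)cc5o4)ccc3OCc3ccccc3)c2OC1c1ccc(OCc2ccccc2)cc1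
F8 | step 15 | (2R,3S,4S)-3-(tert-butyldimethylsilyloxy)-5,7-bis(benzyloxy)-2-[4-(benzyloxy)phenyl]-8-{2-(benzyloxy)-5-[5,7-bis(benzyloxy)-4-oxo-4H-chromen-2-yl]phenyl}chroman-4-ol | O[C@H]1c2c(OCc3ccccc3)cc(OCc3ccccc3)c(-c3cc(-c4cc(=O)c5c(OCc6ccccc6)cc(OCc6ccccc6)cc5o4)ccc3OCc3ccccc3)c2O[C@H](c2ccc(OCc3ccccc3)cc2)[C@H]1O[Si](C)(C)C(C)(C)C
F9 | step 15 | (2R,3R)-3-(tert-butyldimethylsilyloxy)-5,7-bis(benzyloxy)-2-[4-(benzyloxy)phenyl]-8-{2-(benzyloxy)-5-[5,7-bis(benzyloxy)-4-oxo-4H-chromen-2-yl]phenyl}chroman-4-one | O=C1c2c(OCc3ccccc3)cc(OCc3ccccc3)c(-c3cc(-c4cc(=O)c5c(OCc6ccccc6)cc(OCc6ccccc6)cc5o4)ccc3OCc3ccccc3)c2O[C@H](c2ccc(OCc3ccccc3)cc2)[C@H]1O[Si](C)(C)C(C)(C)C
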